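Take the two substrates as rivals for one catalyst and follow what each has lost.

| setting | Wednesday's | Saturday's | Tuesday's | gamma | eta | delta | alpha |
|---|---|---|---|---|---|---|---|
| left-handed substrate | 1.5 M | 1.5 M | 1.5 M | 1.5 M | 1.5 M | 1.5 M | 1.5 M |
| right-handed substrate | 1.5 M | 1.5 M | 1.5 M | 1.5 M | 1.5 M | 1.5 M | 1.5 M |
| gas | 59 mM (held) | 59 mM (held) | 59 mM (held) | 59 mM (held) | 59 mM (held) | 59 mM (held) | 59 mM (held) |
| free catalyst | 14 mM | 23 mM | 34 mM | 15 mM | 15 mM | 30 mM | 30 mM |
| temperature | 45 °C | 65 °C | 45 °C | 50 °C | 80 °C | 50 °C | 80 °C |
| remark | run made earlier | run made earlier | run made earlier |  |  |  |  |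
| time |  |  |  | 8.0 min | 8.0 min | 8.0 min | 8.0 min |

- Wednesday's (time / min: left-handed product / %, right-handed product / %, left-handed substrate / %): 8.00: 3, 17, 51; 15.0: 8, 28, 39; 30.0: 20, 42, 28; 50.0: 37, 50, 12
- Saturday's (time / min: left-handed product / %, right-handed product / %, left-handed substrate / %): 3.00: 20, 15, 28; 6.00: 34, 33, 14; 10.0: 47, 45, 1; 12.0: 48, 51, 4; 15.0: 48, 49, 2
- Tuesday's (time / min: left-handed product / %, right-handed product / %, left-handed substrate / %): 4.00: 3, 10, 49; 12.0: 23, 40, 30; 25.0: 44, 49, 7; 30.0: 46, 49, 1; 50.0: 51, 48, 0

(each reading ± 2 percentage points)

1. all flasks from highest to lowest excess of left-handed product over right-handed product, at 8.0 min (gamma / eta / delta / alpha)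
2. the excess of left-handed product over right-handed product of the flask you put first, at 8.0 min
3. the excess of left-handed product over right-handed product of the flask you put last, at 8.0 min

- free catalyst is single-handed; left-handed substrate and right-handed substrate are mirror images of each other, charged as a racemate, each of them at the stated concentration
- at the start none of the gas is in solution

I assumed that each substrate went at a rate proportional to its own amount, times a common catalyst term. Dividing the two rates and integrating then gave [right-handed substrate]/charge = ([left-handed substrate]/charge)^s, where s, the selectivity factor, is the ratio of the two logarithms. Each substrate was half of what the percentages count, so the product readings gave both fractions. Pooling mid-course readings from Wednesday's and Tuesday's runs, I read s = 3.28 at 45 °C. Saturday's first two readings gave 0.870 at 65 °C. I took ln s as straight in temperature. For gamma and delta, a quarter of the way up that interval, this estimate gave the selectivity factor s = 2.35. For eta and alpha, beyond the readings, it gave 0.322, which favours the left hand.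

Next I built a ladder of clearing times, the time the whole charge takes at the early, nearly steady pace. Wednesday's run gave 41.7 min and Saturday's 8.96 min. Scaling inversely with catalyst and interpolating the logarithm likewise, I got alpha 3.14 min, eta 6.29 min, delta 15.0 min and gamma 30.0 min. So I expected alpha and eta near their end by 8.0 min, with small positive excesses and eta's the larger, and delta and gamma in mid-course. I took the excess as the difference of left-handed and right-handed product over their sum. Setting the geometric mean of the two fractions left equal to the fraction of the whole charge left, I put gamma's left-handed substrate at 83.1% of its charge and its excess at −35.2%. Delta's excess came to −28.5%.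

The forecast gave eta > alpha > delta > gamma, with 15% for the first flask and −50% for the last, arguing: “This implies a selectivity inversion with temperature”. My order was the same, but my excess for gamma stood higher than its −50%.

The flasks gave eta > alpha > delta > gamma, with 15.0% for eta and −37.0% for gamma, 13 percentage points above the forecast's value for the last flask.

    free catalyst + right-handed substrate ⇌ catalyst intermediate B (K = 2.20 /M, k = 49.0 /M/s, Ea = 54.0 kJ/mol, ΔH = −20.0 kJ/mol)
    coupling partner + catalyst intermediate B → free catalyst + right-handed product (k = 5.90 /M/s, Ea = 42.0 kJ/mol)
    free catalyst ⇌ dormant form (K = 2.70, k = 0.00790 /s, Ea = 90.0 kJ/mol, ΔH = −46.0 kJ/mol)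
    free catalyst + left-handed substrate ⇌ catalyst intermediate A (K = 0.390 /M, k = 120 /M/s, Ea = 47.0 kJ/mol, ΔH = 28.0 kJ/mol)
    coupling partner + catalyst intermediate A → free catalyst + left-handed product (k = 95.0 /M/s, Ea = 57.0 kJ/mol)
    gas ⇌ coupling partner, rate k6*(csat - [coupling partner]) (kL = 15.0 /s)
    2 coupling partner → homo dimer (k = 0.700 /M/s, Ea = 54.0 kJ/mol)
    (constants at 80 °C)

Gamma had converted 25.6% by 8.00 min, keeping 84% of its left-handed substrate and 65% of its right-handed substrate. Raised to s = 2.35, that 84% becomes 66.4%. In delta, the 65% of left-handed substrate kept becomes 36.3%, and the flask kept 34% of its right-handed substrate.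

All runs were generated by integration with made-up constants, and the scatter is random.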